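All runs were generated by integration on assumed constants.

At late times I reckon these flasks by what J can still pay for. Counting one J for each L or D that reacts, I call the charged J, in percent of the L and D together, the J budget: 55.0%. That is less than the whole of L and D, so J is the limiting reagent against the pair, but it exceeds L's own 50.0% by a surplus of 5 percentage points.

all flasks: L 0.40 M; D 0.40 M

| run | J | Z | remark | time |
|---|---|---|---|---|
| dawn | 1.1 equiv | 3 mol% | run made earlier |  |
| north | 1.10 equiv | 2.5 mol% |  | 25 h |
| south | 1.10 equiv | 5 mol% |  | 25 h |
| north-west | 1.10 equiv | 10 mol% |  | 25 h |
| west | 1.10 equiv | 20 mol% |  | 25 h |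
| north-east | 1.10 equiv | 40 mol% |  | 25 h |

dawn run (percent of the L and D together charged): time / h: E / % = 2.00: 0.6; 6.00: 4.4; 12.0: 11.4; 20.0: 19.3; 25.0: 22.5

(each reading ± 0.5 percentage points)

- Z is single-handed; L and D are mirror images of each other, charged as a racemate, each of them at the stated concentration
- as a solid, counted per litre of solution: J
- at the start none of J is in solution
- "hardly changes" means that all values lie within two and a half points (for a concentration: within two and a half percent of the largest)
- no earlier run changes the charge of Z; that part of a forecast is a guess

* amount of E at the end, in percent of the L and D together charged for north, south, north-west, west, north-east, in this order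
* the course of these numbers from the first flask to the last (hardly changes / falls, then rises / falls all the way / rises, then falls / rises all the way)

Treating E as coming from L, I take the log of L's share over what remains of it, which in the dawn run at 25.0 h is 0.598. Scaling this with Z, which is a guess because no earlier run changes Z, gives 0.498 in north, or about 19.6% of E, and 7.97 in north-east. That exponent leaves hardly any of L, so in north-east I hold E against the budget: once E stands at 50.0%, the J left over for D and for any other use is the surplus of 5 points. I therefore expect E to rise with Z and flatten at or below that ceiling.

The forecast gives 19.5%, 30.5%, 40%, 46% and 48%, a course that rises all the way, with the words “E should still rise towards the 50% ceiling”.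

The flasks give 19.9%, 29.8%, 37.5%, 42.1% and 44.2%, a course that rises all the way.

    G + Z + L → Z + E (k = 0.00320 M⁻² s⁻¹)
    G + Z + D → Z + X (k = 3.10 × 10⁻⁴ M⁻² s⁻¹)
    J ⇌ G, rate k3*(cs3 - [G]) while solid is left; crystals form when [G] > cs3 (solubility = 0.230 M, k = 8.80 × 10⁻⁵ s⁻¹)
    2 G → Q (k = 7.60 × 10⁻⁶ M⁻¹ s⁻¹)

North-east ends at 44.2% of E with 5.79% of L still there and solid J at 0% of its charge, J being the first to run out. The budget less that E leaves 11 points, of which X holds 9.43%, more than the surplus, while G and Q, counted at two G for each Q, hold 1.36%. In west, E at 42.1%, X at 8.18%, and G and Q at 4.73% add up to 55.0%, with 7.91% of L left.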